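**Retrosynthetic overview**
- Ring numbering used throughout: C1(=O), C2(OMe), C3(H), C4(=O), C5(CH3), C6(C21H43) of the single quinone ring.
- Feature: ring atoms C2–C3–C4–C5, with oxygen on C2 and C4 and the methyl on C5, are a 1,1,3-trioxygenated penta-1,3-diene in disguise. C6–C1 is the triple bond of a 2-ynal whose formyl carbon, attached at C1, is later exchanged for the C1 oxygen.
- Disconnections: quinone 19 ⇐ hydroquinone 18 ⇐ (formyl-to-hydroxyl exchange) para-hydroxybenzaldehyde 16 ⇐ [4+2] of ketene acetal diene 7 with tetracos-2-ynal 13 (bonds C5–C6 and C1–C2), then loss of methanol.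
- Fragments: 7 from propionyl chloride and 1,1-dichloroethene (acylation, methoxide exchange, silylation); 13 from docosan-1-ol (oxidation, one-carbon alkyne homologation, formylation).
- Ring order: the only ring is the carbocycle, closed in step 7 and aromatised in the same flask.

Key step: step 7

Remark: the target has no stereocentre. The sp3 centres of 12 and 14 are racemic and transient, and 5 is a mixture of geometric isomers, so these three are drawn without descriptors.

**Route**

Step 1
Reactants: 1 propionyl chloride; 2 1,1-dichloroethene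
Product: 4 1,1-dichloropent-1-en-3-one, via 1,1,1-trichloropentan-3-one 3 (not isolated)
Conditions: AlCl3 (1.1 equiv), CH2Cl2, 0 °C to rt; ice/aq. HCl; steam distillation (−HCl)
Reagents that add atoms: none
Why: Friedel–Crafts-type acylation of an alkene (Darzens–Nenitzescu acylation): the acylium–AlCl4 pair adds to the CH2 terminus of 2, chloride capture gives 3, and its acidic α-hydrogen allows loss of HCl on steam distillation to the conjugated dichlorovinyl ketone, AlCl3 acting as promoter and returning unchanged to the aqueous phase.

Step 2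
Reactants: 4 1,1-dichloropent-1-en-3-one
Product: 6 1,1-dimethoxypent-1-en-3-one, via 1-chloro-1-methoxypent-1-en-3-one 5 (not isolated)
Conditions: NaOMe (2.2 equiv), MeOH, 0 °C to rt; distillation
Reagents that add atoms: sodium methoxide, [Na+].[O-]C
Why: Two successive conjugate addition–elimination sequences (nucleophilic vinylic substitution) of methoxide at the doubly activated β-carbon should replace both chlorides and give the stabilised push–pull ketene acetal.

Step 3
Reactants: 6 1,1-dimethoxypent-1-en-3-one
Product: 7 (3Z)-1,1-dimethoxy-3-(trimethylsilyloxy)penta-1,3-diene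
Conditions: TMSCl, Et3N, ZnCl2 (cat.), toluene, 40 °C; filtration under Ar; bulb-to-bulb distillation
Reagents that add atoms: chlorotrimethylsilane, C[Si](C)(C)Cl
Why: Soft enolisation and O-silylation (the protocol used for Danishefsky-type dienes) can only enolise toward the ethyl CH2, and under these equilibrating conditions the Z enol ether, with the methyl cis to OSiMe3 and away from the ketene acetal arm, is expected to predominate; any E isomer would converge on the same arene.

Step 4
Reactants: 8 docosan-1-ol
Product: 9 docosanal
Conditions: TEMPO (cat.), PhI(OAc)2, CH2Cl2, 30 °C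
Reagents that add atoms: none
Why: Oxoammonium-mediated (TEMPO) oxidation of a primary alcohol should stop at the aldehyde under anhydrous conditions and tolerates the waxy substrate in warm CH2Cl2.

Step 5
Reactants: 9 docosanal
Product: 10 tricos-1-yne
Conditions: dimethyl (1-diazo-2-oxopropyl)phosphonate, K2CO3, MeOH/THF, rt
Reagents that add atoms: dimethyl (1-diazo-2-oxopropyl)phosphonate, CC(=O)C(=[N+]=[N-])P(=O)(OC)OC
Why: Seyferth–Gilbert homologation in its Ohira–Bestmann form: methanolysis of the reagent frees the diazomethylphosphonate anion, olefination gives a diazoalkene that loses N2, and a 1,2-hydrogen shift of the alkylidene carbene gives the terminal alkyne under conditions mild enough for an enolisable aldehyde.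

Step 6
Reactants: 10 tricos-1-yne
Product: 13 tetracos-2-ynal, via tricos-1-yn-1-yllithium 11 (not isolated), via lithium aminoalkoxide 12 (not isolated)
Conditions: n-BuLi, THF, −20 to 0 °C; DMF, 0 °C to rt; inverse quench into cold aq. KH2PO4/MTBE
Reagents that add atoms: N,N-dimethylformamide, CN(C)C=O
Why: Formylation of a lithium acetylide with DMF: the tetrahedral aminoalkoxide 12 masks the carbonyl until the inverse quench into buffered acid, which protonates the released dimethylamine before it can add to the ynal.

Step 7
Reactants: 7 (3Z)-1,1-dimethoxy-3-(trimethylsilyloxy)penta-1,3-diene; 13 tetracos-2-ynal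
Product: 16 2-henicosyl-4-hydroxy-6-methoxy-3-methylbenzaldehyde, via cyclohexa-1,4-diene cycloadduct 14 (not isolated), via aryl trimethylsilyl ether 15 (not isolated)
Conditions: 7 (1.5 equiv), toluene, rt to 80 °C, Ar; then 1 M aq. HCl/THF, rt
Reagents that add atoms: none
Why: This is a thermal, concerted but asynchronous normal-demand Diels–Alder reaction of an oxygenated (Danishefsky/Brassard-type) diene with an acetylenic carbonyl dienophile, the known entry to resorcinol monoethers; the methyl-bearing diene terminus, which carries the largest HOMO coefficient because the silyloxy and acetal oxygens both donate to it, bonds first to the β-carbon of the ynal (future C6) and the acetal carbon then closes onto the α-carbon (future C1). The six-membered carbocycle is closed by intermolecular [4+2] cycloaddition, which forms C5–C6 and C1–C2 in one operation and gives the 1,4-cyclohexadiene 14. Adduct 14 aromatises by 1,4-elimination of methanol (one acetal methoxy from C2, the hydrogen from C5), which leaves exactly one methoxy on C2, and dilute acid hydrolyses the aryl silyl ether 15 to the C4 phenol. No stereocentre results, since the sp3 centre at C5 of 14 is racemic and is erased on aromatisation. The step needs one regiochemical sense, secured by the matched donor–acceptor polarisation of both partners, and addition at C≡C instead of C=O, secured by leaving out any Lewis acid, which hetero-Diels–Alder or Mukaiyama-type attack on the aldehyde would require. The Z geometry of 7 keeps the methyl on the outside of the s-cis diene, so the reactive conformation is accessible.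

Step 8
Reactants: 16 2-henicosyl-4-hydroxy-6-methoxy-3-methylbenzaldehyde
Product: 18 3-henicosyl-5-methoxy-2-methylbenzene-1,4-diol, via aryl formate 17 (not isolated)
Conditions: 30% aq. H2O2 (1.2 equiv), H2SO4 (cat.), MeOH/CH2Cl2, 0 °C to rt, Ar
Reagents that add atoms: hydrogen peroxide, OO
Why: Dakin-type oxidation under acid catalysis: H2O2 adds to the aldehyde, the electron-rich aryl group (para OH, ortho OMe) migrates to oxygen in a Baeyer–Villiger-type shift, and the formate is methanolysed in the flask; the acidic medium keeps the hydroquinone from autoxidising to a quinone that alkaline peroxide would epoxidise.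

Step 9
Reactants: 18 3-henicosyl-5-methoxy-2-methylbenzene-1,4-diol
Product: 19 3-henicosyl-5-methoxy-2-methylcyclohexa-2,5-diene-1,4-dione (target)
Conditions: Ag2O, Na2SO4, Et2O/CH2Cl2, rt, dark
Reagents that add atoms: none
Why: Ag2O is a mild two-electron oxidant that should convert the hydroquinone into the para-benzoquinone without touching the alkyl chain or the vinylogous ester methoxy group.

**Compound list**
1 | propionyl chloride | CCC(=O)Cl | starting material
2 | 1,1-dichloroethene | C=C(Cl)Cl | starting material
3 | 1,1,1-trichloropentan-3-one | CCC(=O)CC(Cl)(Cl)Cl | intermediate (not isolated)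
4 | 1,1-dichloropent-1-en-3-one | CCC(=O)C=C(Cl)Cl | intermediate
5 | 1-chloro-1-methoxypent-1-en-3-one (mixture of geometric isomers) | CCC(=O)C=C(Cl)OC | intermediate (not isolated)
6 | 1,1-dimethoxypent-1-en-3-one | CCC(=O)C=C(OC)OC | intermediate
7 | (3Z)-1,1-dimethoxy-3-(trimethylsilyloxy)penta-1,3-diene | C/C=C(\O[Si](C)(C)C)C=C(OC)OC | intermediate
8 | docosan-1-ol | CCCCCCCCCCCCCCCCCCCCCCO | starting material
9 | docosanal | CCCCCCCCCCCCCCCCCCCCCC=O | intermediate
10 | tricos-1-yne | CCCCCCCCCCCCCCCCCCCCCC#C | intermediate
11 | tricos-1-yn-1-yllithium | CCCCCCCCCCCCCCCCCCCCCC#C[Li] | intermediate (not isolated)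
12 | lithium 1-(dimethylamino)tetracos-2-yn-1-olate (racemic) | CCCCCCCCCCCCCCCCCCCCCC#CC([O-])N(C)C.[Li+] | intermediate (not isolated)
13 | tetracos-2-ynal | CCCCCCCCCCCCCCCCCCCCCC#CC=O | intermediate
14 | 2-henicosyl-6,6-dimethoxy-3-methyl-4-(trimethylsilyloxy)cyclohexa-1,4-diene-1-carbaldehyde (racemic) | CCCCCCCCCCCCCCCCCCCCCC1=C(C=O)C(OC)(OC)C=C(O[Si](C)(C)C)C1C | intermediate (not isolated)
15 | 2-henicosyl-6-methoxy-3-methyl-4-(trimethylsilyloxy)benzaldehyde | CCCCCCCCCCCCCCCCCCCCCc1c(C)c(O[Si](C)(C)C)cc(OC)c1C=O | intermediate (not isolated)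
16 | 2-henicosyl-4-hydroxy-6-methoxy-3-methylbenzaldehyde | CCCCCCCCCCCCCCCCCCCCCc1c(C)c(O)cc(OC)c1C=O | intermediate
17 | 2-henicosyl-4-hydroxy-6-methoxy-3-methylphenyl formate | CCCCCCCCCCCCCCCCCCCCCc1c(C)c(O)cc(OC)c1OC=O | intermediate (not isolated)
18 | 3-henicosyl-5-methoxy-2-methylbenzene-1,4-diol | CCCCCCCCCCCCCCCCCCCCCc1c(C)c(O)cc(OC)c1O | intermediate
19 | 3-henicosyl-5-methoxy-2-methylcyclohexa-2,5-diene-1,4-dione | CCCCCCCCCCCCCCCCCCCCCC1=C(C)C(=O)C=C(OC)C1=O | target

**Count**
Total steps: 9. Longest linear sequence: 6 steps (steps 4, 5, 6, 7, 8, 9 from docosan-1-ol; the diene branch, steps 1, 2, 3, 7, 8, 9, is equally long).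

**Steps most likely to fail**

Step 7. The cycloaddition at the β-alkylated triple bond may be slow, so that hydrolysis or oligomerisation of the diene, polymerisation of the ynal, or attack at the formyl carbon could compete. The fallback replaces the aldehyde activating group by a methyl ketone. It sets out from tricos-1-yne 10, used as its acetylide 11. Inverse addition of 11 to acetic anhydride in THF at −78 °C should give pentacos-3-yn-2-one F1, a sturdier dienophile that offers no aldehyde. Heated with diene 7 in toluene, F1 should give the adduct 1-[2-henicosyl-6,6-dimethoxy-3-methyl-4-(trimethylsilyloxy)cyclohexa-1,4-dien-1-yl]ethan-1-one F2. Loss of methanol then gives 1-[2-henicosyl-6-methoxy-3-methyl-4-(trimethylsilyloxy)phenyl]ethan-1-one F3, and dilute acid work-up gives 1-(2-henicosyl-4-hydroxy-6-methoxy-3-methylphenyl)ethan-1-one F4. Dakin oxidation of this para-hydroxyaryl ketone (H2O2, NaOH, THF/H2O, Ar) should pass through 2-henicosyl-4-hydroxy-6-methoxy-3-methylphenyl acetate F5, hydrolysed in the flask. Acidification under argon returns the route at hydroquinone 18, so steps 7 and 8 are both replaced.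

Step 8. Peroxide addition to the di-ortho-substituted aldehyde may be slow, hydrogen may migrate in place of aryl to give the benzoic acid, or the electron-rich ring may be over-oxidised. The fallback removes the formyl carbon and installs the C1 oxygen by phenol oxidation. It sets out from 16. Catalytic decarbonylation with [Rh(dppp)2]Cl (dppp = 1,3-bis(diphenylphosphino)propane) in refluxing xylene (Tsuji–Wilkinson type) should give 3-henicosyl-5-methoxy-2-methylphenol F6. The position para to its hydroxyl is the former formyl-bearing carbon C1 and is now free. Teuber oxidation with Fremy's salt, (KSO3)2NO, in CH2Cl2/aq. KH2PO4 with Bu4NHSO4 as phase-transfer agent should oxidise this position to the para-quinone. The route is rejoined directly at 19, so steps 8 and 9 are both replaced.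

Step 3. The trimethylsilyl dienol ether may be lost by hydrolysis during isolation, or the ketene acetal may be cleaved by ZnCl2/TMSCl on warming. The fallback uses a sturdier silyl group made without a Lewis acid and adds a fluoride deprotection. It sets out from 6. Soft enolisation with TBSOTf and Et3N in CH2Cl2 at −78 to 0 °C should give (3Z)-3-(tert-butyldimethylsilyloxy)-1,1-dimethoxypenta-1,3-diene F7, which should survive filtration through Et3N-deactivated silica. Cycloaddition with 13 in toluene, as in step 7, should give 4-(tert-butyldimethylsilyloxy)-2-henicosyl-6,6-dimethoxy-3-methylcyclohexa-1,4-diene-1-carbaldehyde F8. Loss of methanol then gives 4-(tert-butyldimethylsilyloxy)-2-henicosyl-6-methoxy-3-methylbenzaldehyde F9. Bu4NF in THF buffered with AcOH cleaves the silyl ether and returns the route at 16.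

**Further compounds**
F1 | step 7 | pentacos-3-yn-2-one | CCCCCCCCCCCCCCCCCCCCCC#CC(C)=O
F2 | step 7 | 1-[2-henicosyl-6,6-dimethoxy-3-methyl-4-(trimethylsilyloxy)cyclohexa-1,4-dien-1-yl]ethan-1-one (racemic) | CCCCCCCCCCCCCCCCCCCCCC1=C(C(C)=O)C(OC)(OC)C=C(O[Si](C)(C)C)C1C
F3 | step 7 | 1-[2-henicosyl-6-methoxy-3-methyl-4-(trimethylsilyloxy)phenyl]ethan-1-one | CCCCCCCCCCCCCCCCCCCCCc1c(C)c(O[Si](C)(C)C)cc(OC)c1C(C)=O
F4 | step 7 | 1-(2-henicosyl-4-hydroxy-6-methoxy-3-methylphenyl)ethan-1-one | CCCCCCCCCCCCCCCCCCCCCc1c(C)c(O)cc(OC)c1C(C)=O
F5 | step 7 | 2-henicosyl-4-hydroxy-6-methoxy-3-methylphenyl acetate | CCCCCCCCCCCCCCCCCCCCCc1c(C)c(O)cc(OC)c1OC(C)=O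
F6 | step 8 | 3-henicosyl-5-methoxy-2-methylphenol | CCCCCCCCCCCCCCCCCCCCCc1c(C)c(O)cc(OC)c1
F7 | step 3 | (3Z)-3-(tert-butyldimethylsilyloxy)-1,1-dimethoxypenta-1,3-diene | C/C=C(\O[Si](C)(C)C(C)(C)C)C=C(OC)OC
F8 | step 3 | 4-(tert-butyldimethylsilyloxy)-2-henicosyl-6,6-dimethoxy-3-methylcyclohexa-1,4-diene-1-carbaldehyde (racemic) | CCCCCCCCCCCCCCCCCCCCCC1=C(C=O)C(OC)(OC)C=C(O[Si](C)(C)C(C)(C)C)C1C
F9 | step 3 | 4-(tert-butyldimethylsilyloxy)-2-henicosyl-6-methoxy-3-methylbenzaldehyde | CCCCCCCCCCCCCCCCCCCCCc1c(C)c(O[Si](C)(C)C(C)(C)C)cc(OC)c1C=O
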